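Remark on the chemistry: labdane numbering is used throughout (C1–C10 decalin, C11–C13 in ring C, C14–C16 in ring D, C17 on C8, C18/C19 on C4, C20 on C10; α is the face opposite C20). The chiral ligand in step 3 is named for the sense of induction assumed here and would be exchanged for its antipode if that sense proved opposite; the ligand in step 9 is used as the enantiomer that delivers the drawn configuration.

## The problem

The target is a 9α,13:15,16-diepoxylabdane: a trans-decalin (rings A and B) joined through the spiro carbon C9 to a tetrahydrofuran-3-one (ring C: O–C9–C11–C12(=O)–C13), which is joined through a second spiro carbon, C13, to a 2,3-dihydrofuran (ring D: C13–C14=C15–O–C16). Four of the seven stereocentres are fully substituted (C4, C9, C10, C13), and the tertiary ether carbon C9 sits between quaternary C10 and tertiary C8. On the decalin, C19, O6 and C20 are mutually 1,3-diaxial on the β face, so C19 can deliver O6 and the axial C20 methyl can control C8 and C9; but the sense needed at C9 (oxygen α, C11 β) is the opposite of what a carbon nucleophile adding to a C9 carbonyl anti to C20 should give. C13 cannot be trusted to the decalin: seen from ring C its two faces look onto C8/C17/C7 and onto C10/C1/C5, which are nearly alike, so it must be set by a reagent. The enol ether C14=C15–O is acid-labile; C13 is at once allylic, α to the C12 ketone and an ether carbon, so acid can aromatise ring D to a 3-acylfuran with loss of the C9–O bond; base can open the β-alkoxy ketone (retro-oxa-Michael) or expel C16 (retro-aldol). The feature the plan exploits is the oxidation pattern of ring C: C9 and C13 are both carbinol carbons, 1,4-related across C11–C12(=O), so O–C9–C11–C12(=O)–C13 is the cyclised hydrate of a but-2-yne-1,4-diol whose ends are a ketone carbon (C9) and a tertiary dialkynyl carbinol (C13); ring D is likewise the cycloisomer of an ethynyl and a CH2OH group on C13.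

## Retrosynthesis

**Ring D (29 ⇒ 28).** The O–C15 bond is cut, giving alkynol 28 with ethynyl (C14≡C15) and CH2OH (C16) on C13. This cut is preferred to a lactol dehydration or an acetal elimination because the forward step is a redox-neutral isomerisation in amine base, so the acid-labile enol ether appears only in the last step and no hydride reagent meets the C12 ketone. The forward reaction must be endo-selective and must not touch the 6- and 19-hydroxyls.

**Ring C and C9 (28 ⇒ 27 ⇒ 24).** The C9–O bond is cut and the C12 carbonyl is transposed back to a C9 carbinol, giving ynediol 24. The neighbouring cuts (C9–C11 by a carbon nucleophile, or C13–O9 onto a furan) put carbon on the α face of C9 or fight furan aromaticity. Here the C9 carbinol is sacrificed to an exocyclic enone and oxygen, not carbon, arrives anti to C20. The precursor 24 is open-chain between the decalin and C13, with C9 as a stereochemically irrelevant carbinol. The forward cascade must transpose only the C9 hydroxyl and must close the five-membered ring (O13), not a six-membered one (O16).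

**C9–C11 (24 ⇒ 23 ⇒ 11 + 21).** The C9–C11 bond is cut to ketone 11 and terminal alkyne 21; an acetylide is the one carbon nucleophile small enough for this ketone and its facial selectivity does not matter. The 19,6β-lactone of 23 is reduced to the diol at this stage (24), before any ketone exists at C12, which removes a later chemoselectivity problem.

**C13 (21 ⇒ 20 ⇒ 19 ⇒ 17 ⇒ 15 + 16; 15 ⇒ 12 + 13).** C13 is made as a tertiary carbinol with two different alkynes by enantioselective addition of alkyne 16 to the alkynyl α-keto ester 15, itself from alkyne 12 and oxalate 13. The ester of 17 becomes C16 and the two silyl groups keep the alkynes distinct until one has become C11≡C12 (through diols 18 and 19 and silyl ethers 20 and 21). This places the uncontrollable centre of the target in a five-carbon fragment under catalyst control.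

**O6 and C8 (11 ⇒ 9 ⇒ 8 ⇒ 7).** The C8 methyl is cut to ketone 9 (only C8 can be enolised). The C6–O bond and the C5–H bond are cut through iodolactone 8 back to Δ5(6)-ester 7: the axial C19 carboxyl is the only group placed to deliver oxygen to the hindered 6β position, and the lactone protects both oxygens until step 14.

**Ring A (7 ⇒ 6 ⇒ 5 ⇒ 3 + 4; 3 ⇒ 1 + 2).** The C4–C5 bond is cut by a retro-aldol of ketol 6 to the achiral dione enoate 5, made from dione 1, acrolein 2 and ylide 4 via aldehyde 3. Compared with a Robinson annulation this leaves no C3 oxygen to remove, sets C4 and C10 in one desymmetrising step, and leaves the second dione carbonyl as the C9 ketone. The forward reductive aldol must distinguish two enantiotopic ketones and place the ester cis to the C10 methyl.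

## Roads not taken

**Alternative 1:** the most obvious, biomimetic cut. Cut C9–C11 with a carbon nucleophile that already contains the 3-substituted furan, then form the C13–O9 bond by acid-promoted dearomative addition of the 9-hydroxyl of A1 to the furan, giving prefuran A2, and oxidise C12 last. The chosen plan is better for four reasons. Carbon nucleophiles should add to the C9 ketone anti to C20, giving the 9β-hydroxyl rather than the 9α-hydroxyl of A1. The spiro-etherification runs against furan aromaticity under the acid that reopens it. C13 would form under control of the near-isosteric C8 and C10 flanks. A2 would still need a selective oxidation of C12 next to an enol ether.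

**Alternative 2:** Petasis–Ferrier route. Cut C9–C11 within ring C: condense ketone 11 with the α-hydroxy acid corresponding to ester 17 to give spiro-dioxolanone A3, methylenate to enol acetal A4, and let a Lewis acid trigger oxocarbenium–enolate recombination. The connectivity is right, but the step delivers carbon (C11) to a C9 oxocarbenium, again anti to C20, and should give the C9 epimer A5. Ketalisation of this hindered ketone with a tertiary hydroxy acid is also doubtful. The chosen plan turns the same facial bias to advantage by delivering oxygen.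

**Alternative 3:** late single-atom insertion. Carry an achiral spiro-cyclobutanone through the ynediol cascade to A6, in which C13 is not yet a stereocentre, and create ring D by Baeyer–Villiger oxygen insertion to lactone A7, followed by reduction and dehydration. The fragment is simpler, but C13 would be created by choosing between two CH2 groups that differ only through the C8/C10 environment, with no basis for predicting the outcome. Converting lactone A7 to the enol ether also needs hydride chemistry beside the C12 ketone, adding at least three redox and protection steps. The chosen plan fixes C13 early and forms ring D by isomerisation.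

Key step: step 15

## Route

Step 1
Reactants: 1 2-methylcyclohexane-1,3-dione; 2 acrolein (prop-2-enal)
Product: 3 3-(1-methyl-2,6-dioxocyclohexyl)propanal
Conditions: H2O, rt
Reagents that add atoms: none
Why: Michael addition of a cyclic 1,3-dione to acrolein in water is a standard entry to 2,2-disubstituted diones; no stereocentre is formed.

Step 2
Reactants: 3 3-(1-methyl-2,6-dioxocyclohexyl)propanal; 4 methyl 2-(triphenylphosphoranylidene)propanoate
Product: 5 methyl (2E)-2-methyl-5-(1-methyl-2,6-dioxocyclohexyl)pent-2-enoate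
Conditions: CH2Cl2, rt
Reagents that add atoms: none
Why: Wittig olefination with a stabilised ylide should be selective for the aldehyde over the hindered ketones and give the E trisubstituted enoate.

Step 3
Reactants: 5 methyl (2E)-2-methyl-5-(1-methyl-2,6-dioxocyclohexyl)pent-2-enoate
Product: 6 methyl 5β-hydroxy-4α,10β-dimethyl-9-oxo-cis-decalin-4β-carboxylate (ester, 5-hydroxyl and 10-methyl all β)
Conditions: Cu(OAc)2 (5 mol %), (R)-DTBM-SEGPHOS (5.5 mol %), PhSiH3 (1.2 equiv), toluene, −30 °C; aq. NH4F work-up
Reagents that add atoms: none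
Why: Copper hydride reductive aldol cyclisation of an enoate-tethered 2,2-disubstituted 1,3-dione: hydride adds to C3 and the enolate carbon C4 closes ring A on the one enantiotopic ketone selected by the chiral bisphosphine, which fixes C10 and C4 absolutely. Axial attack on the ring B carbonyl through a closed Zimmerman–Traxler transition state should give the cis ketol with the ester equatorial on ring A and gauche to the axial C5 oxygen, i.e. ester cis to the 5-hydroxyl and to C20 (4β-CO2Me, 4α-Me).

Step 4
Reactants: 6 methyl 5β-hydroxy-4α,10β-dimethyl-9-oxo-cis-decalin-4β-carboxylate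
Product: 7 methyl 4α,10β-dimethyl-9-oxo-Δ5(6)-octalin-4β-carboxylate
Conditions: Burgess reagent, toluene, 60 °C
Reagents that add atoms: none
Why: Burgess dehydration (syn elimination) of the tertiary alcohol; only C6 carries β-hydrogens because C4 and C10 are quaternary, so the Δ5(6) alkene is the only possible product. The concerted pathway avoids a C5 cation that could trigger methyl shifts.

Step 5
Reactants: 7 methyl 4α,10β-dimethyl-9-oxo-Δ5(6)-octalin-4β-carboxylate
Product: 8 5α-iodo-4α,10β-dimethyl-9-oxodecalin-19,6β-olide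
Conditions: I2 (3 equiv), MeCN, rt, dark
Reagents that add atoms: iodine, II
Why: Iodolactonisation with participation of the ester carbonyl and loss of iodomethane: iodine should add to the open α face and the axial C19 carbonyl oxygen should open the iodonium at C6 from the β face, giving the γ-lactone and setting 6β-O. Attack at C5 would need a β-lactone.

Step 6
Reactants: 8 5α-iodo-4α,10β-dimethyl-9-oxodecalin-19,6β-olide
Product: 9 4α,10β-dimethyl-9-oxo-trans-decalin-19,6β-olide (5α-H)
Conditions: Bu3SnH, AIBN (cat.), toluene, 80 °C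
Reagents that add atoms: none
Why: Radical deiodination; the C5 radical should take hydrogen from the α face because the β face is covered by the lactone bridge and C20, which sets the trans ring fusion (5α-H).

Step 7
Reactants: 9 4α,10β-dimethyl-9-oxo-trans-decalin-19,6β-olide
Product: 11 4α,8α,10β-trimethyl-9-oxo-trans-decalin-19,6β-olide, via lithium enolate 10 (not isolated)
Conditions: LDA (commercial solution), THF, −78 °C; MeI, −78 → −20 °C
Reagents that add atoms: iodomethane, CI
Why: Kinetic enolate alkylation; only C8 can be enolised (C10 and C4 are quaternary) and iodomethane should approach anti to the axial C20 methyl. This gives the equatorial 8α-methyl, which is also the thermodynamic epimer.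

Step 8
Reactants: 12 ethynyl(triisopropyl)silane; 13 diethyl oxalate
Product: 15 ethyl 2-oxo-4-(triisopropylsilyl)but-3-ynoate, via lithium acetylide 14 (not isolated)
Conditions: n-BuLi, THF, −78 °C; added to 13 (3 equiv), THF, −78 °C
Reagents that add atoms: none
Why: Acylation of a lithium acetylide by excess oxalate at low temperature should stop at the α-keto ester.

Step 9
Reactants: 15 ethyl 2-oxo-4-(triisopropylsilyl)but-3-ynoate; 16 ethynyl(trimethyl)silane
Product: 17 ethyl (2R)-2-hydroxy-4-(triisopropylsilyl)-2-[(trimethylsilyl)ethynyl]but-3-ynoate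
Conditions: Zn(OTf)2 (20 mol %), threo-2-(dimethylamino)-3-(tert-butyldimethylsilyloxy)-1-(4-nitrophenyl)propan-1-ol (22 mol %, enantiomer chosen for the 2R configuration of 17), Et3N (30 mol %), toluene, 40 °C
Reagents that add atoms: none
Why: Zinc-mediated catalytic enantioselective alkynylation of an α-keto ester with a chiral amino alcohol; the chelating ester and the alkynyl group differentiate the two faces of the ketone, which is far more electrophilic than the ester or the silyl-shielded ynone β-carbon. This step sets C13 (R), whose four substituents are never exchanged afterwards.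

Step 10
Reactants: 17 ethyl (2R)-2-hydroxy-4-(triisopropylsilyl)-2-[(trimethylsilyl)ethynyl]but-3-ynoate
Product: 19 (2R)-2-ethynyl-4-(triisopropylsilyl)but-3-yne-1,2-diol, via silylated diol 18 (not isolated)
Conditions: NaBH4, MeOH, 0 °C; then K2CO3, MeOH, rt
Reagents that add atoms: none
Why: Borohydride reduction of the α-hydroxy ester to the 1,2-diol, then carbonate methanolysis of the trimethylsilyl alkyne only; the triisopropylsilyl alkyne is stable, so the two alkynes stay different and C13 stays stereogenic.

Step 11
Reactants: 19 (2R)-2-ethynyl-4-(triisopropylsilyl)but-3-yne-1,2-diol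
Product: 20 (2R)-1-[(tert-butyldiphenylsilyl)oxy]-2-ethynyl-4-(triisopropylsilyl)but-3-yn-2-ol
Conditions: TBDPSCl, imidazole, CH2Cl2, 0 °C
Reagents that add atoms: tert-butyl(chloro)diphenylsilane, CC(C)(C)[Si](Cl)(c1ccccc1)c1ccccc1
Why: Selective silylation of the primary hydroxyl (future O16) with an acid-stable group that must survive step 15.

Step 12
Reactants: 20 (2R)-1-[(tert-butyldiphenylsilyl)oxy]-2-ethynyl-4-(triisopropylsilyl)but-3-yn-2-ol
Product: 21 tert-butyl{[(2R)-2-ethynyl-2-[(triethylsilyl)oxy]-4-(triisopropylsilyl)but-3-yn-1-yl]oxy}diphenylsilane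
Conditions: TESOTf, 2,6-lutidine, CH2Cl2, −78 → 0 °C
Reagents that add atoms: triethylsilyl trifluoromethanesulfonate, CC[Si](CC)(CC)OS(=O)(=O)C(F)(F)F
Why: Silyl triflate silylation of the hindered tertiary propargylic alcohol; the O13 silyl ether later directs the transposition in step 15 and is the only silyl group cleaved there.

Step 13
Reactants: 21 tert-butyl{[(2R)-2-ethynyl-2-[(triethylsilyl)oxy]-4-(triisopropylsilyl)but-3-yn-1-yl]oxy}diphenylsilane; 11 4α,8α,10β-trimethyl-9-oxo-trans-decalin-19,6β-olide
Product: 23 (8βH,13R)-16-[(tert-butyldiphenylsilyl)oxy]-9-hydroxy-13-[(triethylsilyl)oxy]-15-(triisopropylsilyl)labda-11,14-diyn-19,6β-olide (C9 epimers; the 9β-hydroxy isomer is drawn), via lithium acetylide 22 (not isolated)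
Conditions: n-BuLi, THF, −78 °C; then 11, −78 → −30 °C
Reagents that add atoms: none
Why: 1,2-Addition of a lithium acetylide to a hindered ketone; the neopentyl lactone carbonyl should be much less reactive at low temperature. The C9 configuration formed here is irrelevant because step 15 erases it.

Step 14
Reactants: 23 (8βH,13R)-16-[(tert-butyldiphenylsilyl)oxy]-9-hydroxy-13-[(triethylsilyl)oxy]-15-(triisopropylsilyl)labda-11,14-diyn-19,6β-olide
Product: 24 (8βH,13R)-16-[(tert-butyldiphenylsilyl)oxy]-13-[(triethylsilyl)oxy]-15-(triisopropylsilyl)labda-11,14-diyne-6β,9,19-triol (C9 epimers)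
Conditions: LiBH4, THF/MeOH, 0 → 40 °C
Reagents that add atoms: none
Why: Borohydride reduction of the lactone to the 6β,19-diol while no ketone is present; alkynes and silyl ethers are inert to LiBH4.

Step 15
Reactants: 24 (8βH,13R)-16-[(tert-butyldiphenylsilyl)oxy]-13-[(triethylsilyl)oxy]-15-(triisopropylsilyl)labda-11,14-diyne-6β,9,19-triol
Product: 27 (8βH,13R)-16-[(tert-butyldiphenylsilyl)oxy]-6β,19-dihydroxy-15-(triisopropylsilyl)-9α,13-epoxylabd-14-yn-12-one, via silyloxy enone 25 (not isolated), via hydroxy enone 26 (not isolated)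
Conditions: Ph3PAuNTf2 (5 mol %), MeOH (2 equiv), toluene, rt; then CSA (0.2 equiv), MeOH, 0 °C → rt
Reagents that add atoms: none
Why: The cationic monovalent gold catalyst activates the C11≡C12 bond and the only free propargylic hydroxyl (on C9) undergoes 1,3-transposition (Meyer–Schuster rearrangement), which destroys the C9 stereocentre of 24 and gives exocyclic enone 25 with the carbonyl fixed at C12. The closest known reactions are gold-catalysed Meyer–Schuster rearrangements of tertiary propargylic alcohols and the mercury- or acid-mediated conversion of but-2-yne-1,4-diols into tetrahydrofuran-3-ones. Acidic methanol then removes the triethylsilyl group from O13 to give 26, whose tertiary hydroxyl adds to C9 of the protonated enone. Ring C closes in a formally 5-endo-trig oxa-Michael mode, feasible because the protonated β,β-disubstituted enone has allyl-cation character at C9. The new C9 stereocentre is controlled by the decalin: O13 enters axially on the α face, anti to the axial C20 methyl on C10, so oxygen ends α and C11 β, which should also be the more stable epimer. Regioselectivity of the transposition is secured because O13 is silylated and C13 carries the electron-withdrawing CH2OSi and alkynyl groups, so only C9 should ionise. Ring-size selectivity is secured because O16 stays as an acid-stable silyl ether, which excludes 6-endo closure, and the hindered triisopropylsilyl alkyne should not engage the catalyst. C8 and C13 are not touched, since no bond to either is broken.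

Step 16
Reactants: 27 (8βH,13R)-16-[(tert-butyldiphenylsilyl)oxy]-6β,19-dihydroxy-15-(triisopropylsilyl)-9α,13-epoxylabd-14-yn-12-one
Product: 28 (8βH,13R)-6β,16,19-trihydroxy-9α,13-epoxylabd-14-yn-12-one
Conditions: TBAF, AcOH (1:1), THF, 0 °C → rt
Reagents that add atoms: none
Why: Fluoride cleaves the O16 silyl ether and the C-silyl alkyne in one operation; acetic acid buffering keeps the medium non-basic to suppress retro-aldol loss of C16 and retro-oxa-Michael opening of ring C.

Step 17
Reactants: 28 (8βH,13R)-6β,16,19-trihydroxy-9α,13-epoxylabd-14-yn-12-one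
Product: 29 (8βH,13R)-6β,19-dihydroxy-9α,13:15,16-diepoxylabd-14-en-12-one (CNP0176827.1)
Conditions: W(CO)6 (25 mol %), Et3N, THF, hν (350 nm), 55 °C
Reagents that add atoms: none
Why: Endo-selective cycloisomerisation of a but-3-yn-1-ol through a metal vinylidene (alkynol cycloisomerisation): O16 adds to C15 and ring D forms as the 2,3-dihydrofuran in amine base, never in acid. The 6- and 19-hydroxyls cannot reach the alkyne, and no stereocentre is formed or disturbed.

## Compound list

1 | 2-methylcyclohexane-1,3-dione | CC1C(=O)CCCC1=O | starting material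
2 | acrolein (prop-2-enal) | C=CC=O | starting material
3 | 3-(1-methyl-2,6-dioxocyclohexyl)propanal | O=CCCC1(C)C(=O)CCCC1=O | intermediate
4 | methyl 2-(triphenylphosphoranylidene)propanoate | COC(=O)C(C)=P(c1ccccc1)(c1ccccc1)c1ccccc1 | starting material
5 | methyl (2E)-2-methyl-5-(1-methyl-2,6-dioxocyclohexyl)pent-2-enoate | COC(=O)/C(C)=C/CCC1(C)C(=O)CCCC1=O | intermediate
6 | methyl 5β-hydroxy-4α,10β-dimethyl-9-oxo-cis-decalin-4β-carboxylate | C1CC[C@]2(O)[C@@](C)(C(=O)OC)CCC[C@]2(C)C1=O | intermediate
7 | methyl 4α,10β-dimethyl-9-oxo-Δ5(6)-octalin-4β-carboxylate | C1CC=C2[C@@](C)(C(=O)OC)CCC[C@]2(C)C1=O | intermediate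
8 | 5α-iodo-4α,10β-dimethyl-9-oxodecalin-19,6β-olide | C1C[C@@H](O3)[C@@]2(I)[C@@](C)(C3=O)CCC[C@]2(C)C1=O | intermediate
9 | 4α,10β-dimethyl-9-oxo-trans-decalin-19,6β-olide (5α-H) | C1C[C@@H](O3)[C@H]2[C@@](C)(C3=O)CCC[C@]2(C)C1=O | intermediate
10 | lithium Δ8(9)-enolate of 9 | [Li]OC1=CC[C@@H](O3)[C@H]2[C@@](C)(C3=O)CCC[C@@]21C | intermediate
11 | 4α,8α,10β-trimethyl-9-oxo-trans-decalin-19,6β-olide | C[C@@H]1C[C@@H](O3)[C@H]2[C@@](C)(C3=O)CCC[C@]2(C)C1=O | intermediate
12 | ethynyl(triisopropyl)silane | C#C[Si](C(C)C)(C(C)C)C(C)C | starting material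
13 | diethyl oxalate | CCOC(=O)C(=O)OCC | starting material
14 | lithium (triisopropylsilyl)acetylide | [Li]C#C[Si](C(C)C)(C(C)C)C(C)C | intermediate
15 | ethyl 2-oxo-4-(triisopropylsilyl)but-3-ynoate | CCOC(=O)C(=O)C#C[Si](C(C)C)(C(C)C)C(C)C | intermediate
16 | ethynyl(trimethyl)silane | C#C[Si](C)(C)C | starting material
17 | ethyl (2R)-2-hydroxy-4-(triisopropylsilyl)-2-[(trimethylsilyl)ethynyl]but-3-ynoate | C[Si](C)(C)C#C[C@](C(=O)OCC)(C#C[Si](C(C)C)(C(C)C)C(C)C)O | intermediate
18 | (2R)-4-(triisopropylsilyl)-2-[(trimethylsilyl)ethynyl]but-3-yne-1,2-diol | C[Si](C)(C)C#C[C@](CO)(C#C[Si](C(C)C)(C(C)C)C(C)C)O | intermediate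
19 | (2R)-2-ethynyl-4-(triisopropylsilyl)but-3-yne-1,2-diol | C#C[C@](CO)(C#C[Si](C(C)C)(C(C)C)C(C)C)O | intermediate
20 | (2R)-1-[(tert-butyldiphenylsilyl)oxy]-2-ethynyl-4-(triisopropylsilyl)but-3-yn-2-ol | C#C[C@](CO[Si](c1ccccc1)(c1ccccc1)C(C)(C)C)(C#C[Si](C(C)C)(C(C)C)C(C)C)O | intermediate
21 | tert-butyl{[(2R)-2-ethynyl-2-[(triethylsilyl)oxy]-4-(triisopropylsilyl)but-3-yn-1-yl]oxy}diphenylsilane | C#C[C@](CO[Si](c1ccccc1)(c1ccccc1)C(C)(C)C)(C#C[Si](C(C)C)(C(C)C)C(C)C)O[Si](CC)(CC)CC | intermediate
22 | lithium acetylide of 21 | [Li]C#C[C@](CO[Si](c1ccccc1)(c1ccccc1)C(C)(C)C)(C#C[Si](C(C)C)(C(C)C)C(C)C)O[Si](CC)(CC)CC | intermediate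
23 | (8βH,13R)-16-[(tert-butyldiphenylsilyl)oxy]-9-hydroxy-13-[(triethylsilyl)oxy]-15-(triisopropylsilyl)labda-11,14-diyn-19,6β-olide (C9 epimers; 9β-hydroxy isomer drawn) | C[C@@H]1C[C@@H](O3)[C@H]2[C@@](C)(C3=O)CCC[C@]2(C)[C@]1(O)C#C[C@](CO[Si](c4ccccc4)(c4ccccc4)C(C)(C)C)(C#C[Si](C(C)C)(C(C)C)C(C)C)O[Si](CC)(CC)CC | intermediate
24 | (8βH,13R)-16-[(tert-butyldiphenylsilyl)oxy]-13-[(triethylsilyl)oxy]-15-(triisopropylsilyl)labda-11,14-diyne-6β,9,19-triol (C9 epimers; 9β-hydroxy isomer drawn) | C[C@@H]1C[C@@H](O)[C@H]2[C@@](C)(CO)CCC[C@]2(C)[C@]1(O)C#C[C@](CO[Si](c3ccccc3)(c3ccccc3)C(C)(C)C)(C#C[Si](C(C)C)(C(C)C)C(C)C)O[Si](CC)(CC)CC | intermediate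
25 | (8βH,13R)-16-[(tert-butyldiphenylsilyl)oxy]-6β,19-dihydroxy-13-[(triethylsilyl)oxy]-15-(triisopropylsilyl)labd-9(11)-en-14-yn-12-one (alkene geometry not defined) | C[C@@H]1C[C@@H](O)[C@H]2[C@@](C)(CO)CCC[C@]2(C)C1=CC(=O)[C@](CO[Si](c3ccccc3)(c3ccccc3)C(C)(C)C)(C#C[Si](C(C)C)(C(C)C)C(C)C)O[Si](CC)(CC)CC | intermediate
26 | (8βH,13R)-16-[(tert-butyldiphenylsilyl)oxy]-6β,13,19-trihydroxy-15-(triisopropylsilyl)labd-9(11)-en-14-yn-12-one (alkene geometry not defined) | C[C@@H]1C[C@@H](O)[C@H]2[C@@](C)(CO)CCC[C@]2(C)C1=CC(=O)[C@](CO[Si](c3ccccc3)(c3ccccc3)C(C)(C)C)(C#C[Si](C(C)C)(C(C)C)C(C)C)O | intermediate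
27 | (8βH,13R)-16-[(tert-butyldiphenylsilyl)oxy]-6β,19-dihydroxy-15-(triisopropylsilyl)-9α,13-epoxylabd-14-yn-12-one | C[C@@H]1C[C@@H](O)[C@H]2[C@@](C)(CO)CCC[C@]2(C)[C@@]12CC(=O)[C@](CO[Si](c3ccccc3)(c3ccccc3)C(C)(C)C)(C#C[Si](C(C)C)(C(C)C)C(C)C)O2 | intermediate
28 | (8βH,13R)-6β,16,19-trihydroxy-9α,13-epoxylabd-14-yn-12-one | C[C@@H]1C[C@@H](O)[C@H]2[C@@](C)(CO)CCC[C@]2(C)[C@@]12CC(=O)[C@](CO)(C#C)O2 | intermediate
29 | (8βH,13R)-6β,19-dihydroxy-9α,13:15,16-diepoxylabd-14-en-12-one (CNP0176827.1) | C[C@@H]1C[C@@H](O)[C@H]2[C@@](C)(CO)CCC[C@]2(C)[C@@]12CC(=O)[C@]1(C=COC1)O2 | target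

## Step count and risks

Total: 17 steps. Longest linear sequence: 12 steps (steps 1–7, then 13–17); the C13 branch (steps 8–12) is 5 steps before the union.

**Step 15 (key step).** Three things may go wrong: transposition in the wrong direction if the O13 silyl group is lost early and C13 ionises; Rupe-type dehydration toward C8 or a methyl shift from C10 to a cationic C9; and acid-mediated equilibration of the oxa-Michael adduct eroding the α selectivity at C9. Fallback: starting from 24, the triethylsilyl group is removed selectively (HF·pyridine, pyridine, THF, 0 °C) to give the tetrol (8βH,13R)-16-[(tert-butyldiphenylsilyl)oxy]-15-(triisopropylsilyl)labda-11,14-diyne-6β,9,13,19-tetrol F1. CO2-promoted hydration (AgOAc cat., DBU, CO2 1 atm, wet MeCN) follows, in which only the accessible O13 forms a carbonate that delivers oxygen to C12 by 5-exo-dig attack; hydrolysis gives the dihydroxy ketone (8βH,13R)-16-[(tert-butyldiphenylsilyl)oxy]-6β,9,13,19-tetrahydroxy-15-(triisopropylsilyl)labd-14-yn-12-one F2. CSA in CH2Cl2 then effects β-elimination of the C9 hydroxyl and α-face ring closure, and the route is rejoined at 27.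

**Step 3.** The α-methyl enolate must form a quaternary carbon between two fully substituted carbons, so simple conjugate reduction without closure, 1,2-reduction of the dione carbonyls, or weak discrimination between the two ketones are the likely failures. Fallback: starting from 5, an enzymatic reduction (a ketoreductase with cofactor recycling, or baker's yeast) desymmetrises the dione to the hydroxy ketone methyl (2E)-5-[(1R,2S)-2-hydroxy-1-methyl-6-oxocyclohexyl]-2-methylpent-2-enoate F3. Stoichiometric [(Ph3P)CuH]6 in toluene then closes ring A on the single remaining ketone under substrate control to give the diol ester methyl 5β,9β-dihydroxy-4α,10β-dimethyl-cis-decalin-4β-carboxylate F4, and Dess–Martin oxidation of the secondary C9 alcohol rejoins the route at 6.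

**Step 9.** The alkynyl substituent of 15 is slim, so face discrimination may be poor, and conjugate addition to the ynone may compete. Fallback: starting from 12, Sonogashira coupling (PdCl2(PPh3)2, CuI, i-Pr2NH) with 2-bromoprop-2-en-1-ol F5 gives the enynol 2-methylidene-4-(triisopropylsilyl)but-3-yn-1-ol F6. Sharpless asymmetric epoxidation (Ti(OiPr)4, L-(+)-diethyl tartrate, t-BuOOH, CH2Cl2, −20 °C) gives the epoxy alcohol [(2S)-2-[(triisopropylsilyl)ethynyl]oxiran-2-yl]methanol F7, and Dess–Martin oxidation gives the epoxy aldehyde (2R)-2-[(triisopropylsilyl)ethynyl]oxirane-2-carbaldehyde F8. Ohira–Bestmann homologation (K2CO3, MeOH) gives the diynyl epoxide (2R)-2-ethynyl-2-[(triisopropylsilyl)ethynyl]oxirane F9, and hydroxide opening at the CH2 terminus (NaOH, DMSO/H2O, 60 °C) rejoins the route at 19.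

**Step 5.** The methyl ester may participate too slowly (the dealkylation step), the iodonium intermediate may lose a proton to give allylic iodides, or the tertiary iodide may eliminate. Fallback: starting from 7, nucleophilic demethylation (LiI, pyridine, reflux) gives the acid 4α,10β-dimethyl-9-oxo-Δ5(6)-octalin-4β-carboxylic acid F10, and carboxylate-mediated iodolactonisation (I2, NaHCO3, MeCN) rejoins the route at 8.

**Step 17.** Retro-aldol loss of C16 from the β-hydroxy ketone in amine base, slow vinylidene formation at the neopentyl alkyne, or aromatisation of ring D during isolation may intervene. Fallback: starting from 28, 5-endo-dig iodoetherification (I2, NaHCO3, MeCN, 0 °C) gives the vinyl iodide (8βH)-6β,19-dihydroxy-14-iodo-9α,13:15,16-diepoxylabd-14-en-12-one F11 (C13 as in 29). Reductive removal of the vinylic iodine (Bu3SnH, Pd(PPh3)4, a zerovalent palladium catalyst, THF) rejoins the route at 29.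

## Further compounds

F1 | step 15 | (8βH,13R)-16-[(tert-butyldiphenylsilyl)oxy]-15-(triisopropylsilyl)labda-11,14-diyne-6β,9,13,19-tetrol | C[C@@H]1C[C@@H](O)[C@H]2[C@@](C)(CO)CCC[C@]2(C)[C@]1(O)C#C[C@](CO[Si](c3ccccc3)(c3ccccc3)C(C)(C)C)(C#C[Si](C(C)C)(C(C)C)C(C)C)O
F2 | step 15 | (8βH,13R)-16-[(tert-butyldiphenylsilyl)oxy]-6β,9,13,19-tetrahydroxy-15-(triisopropylsilyl)labd-14-yn-12-one | C[C@@H]1C[C@@H](O)[C@H]2[C@@](C)(CO)CCC[C@]2(C)[C@]1(O)CC(=O)[C@](CO[Si](c3ccccc3)(c3ccccc3)C(C)(C)C)(C#C[Si](C(C)C)(C(C)C)C(C)C)O
F3 | step 3 | methyl (2E)-5-[(1R,2S)-2-hydroxy-1-methyl-6-oxocyclohexyl]-2-methylpent-2-enoate | COC(=O)/C(C)=C/CC[C@@]1(C)C(=O)CCC[C@@H]1O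
F4 | step 3 | methyl 5β,9β-dihydroxy-4α,10β-dimethyl-cis-decalin-4β-carboxylate | C1CC[C@]2(O)[C@@](C)(C(=O)OC)CCC[C@]2(C)[C@H]1O
F5 | step 9 | 2-bromoprop-2-en-1-ol | OCC(Br)=C
F6 | step 9 | 2-methylidene-4-(triisopropylsilyl)but-3-yn-1-ol | OCC(=C)C#C[Si](C(C)C)(C(C)C)C(C)C
F7 | step 9 | [(2S)-2-[(triisopropylsilyl)ethynyl]oxiran-2-yl]methanol | OC[C@@]1(C#C[Si](C(C)C)(C(C)C)C(C)C)CO1
F8 | step 9 | (2R)-2-[(triisopropylsilyl)ethynyl]oxirane-2-carbaldehyde | O=C[C@@]1(C#C[Si](C(C)C)(C(C)C)C(C)C)CO1
F9 | step 9 | (2R)-2-ethynyl-2-[(triisopropylsilyl)ethynyl]oxirane | C#C[C@@]1(C#C[Si](C(C)C)(C(C)C)C(C)C)CO1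
F10 | step 5 | 4α,10β-dimethyl-9-oxo-Δ5(6)-octalin-4β-carboxylic acid | C1CC=C2[C@@](C)(C(=O)O)CCC[C@]2(C)C1=O
F11 | step 17 | (8βH)-6β,19-dihydroxy-14-iodo-9α,13:15,16-diepoxylabd-14-en-12-one (C13 as in 29) | C[C@@H]1C[C@@H](O)[C@H]2[C@@](C)(CO)CCC[C@]2(C)[C@@]12CC(=O)[C@]1(C(I)=COC1)O2
A1 | alternative 1 | (8βH)-15,16-epoxylabda-13(16),14-diene-6β,9α,19-triol | C[C@@H]1C[C@@H](O)[C@H]2[C@@](C)(CO)CCC[C@]2(C)[C@@]1(O)CCc1ccoc1
A2 | alternative 1 | (8βH,13R)-9α,13:15,16-diepoxylabd-14-ene-6β,19-diol | C[C@@H]1C[C@@H](O)[C@H]2[C@@](C)(CO)CCC[C@]2(C)[C@@]12CC[C@]1(C=COC1)O2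
A3 | alternative 2 | spiro-1,3-dioxolan-4-one of ketone 11 at C9 (ether oxygen α) carrying the C13 substituents of 21 | C[C@@H]1C[C@@H](O3)[C@H]2[C@@](C)(C3=O)CCC[C@]2(C)[C@@]14OC(=O)[C@](CO[Si](c5ccccc5)(c5ccccc5)C(C)(C)C)(C#C[Si](C(C)C)(C(C)C)C(C)C)O4
A4 | alternative 2 | 4-methylidene-1,3-dioxolane (enol acetal) derived from A3 | C[C@@H]1C[C@@H](O3)[C@H]2[C@@](C)(C3=O)CCC[C@]2(C)[C@@]14OC(=C)[C@](CO[Si](c5ccccc5)(c5ccccc5)C(C)(C)C)(C#C[Si](C(C)C)(C(C)C)C(C)C)O4
A5 | alternative 2 | (8βH,13R)-16-[(tert-butyldiphenylsilyl)oxy]-12-oxo-15-(triisopropylsilyl)-9β,13-epoxylabd-14-yn-19,6β-olide (C9 epimer of the ring C ketone) | C[C@@H]1C[C@@H](O3)[C@H]2[C@@](C)(C3=O)CCC[C@]2(C)[C@]14CC(=O)[C@](CO[Si](c5ccccc5)(c5ccccc5)C(C)(C)C)(C#C[Si](C(C)C)(C(C)C)C(C)C)O4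
A6 | alternative 3 | spiro-cyclobutanone analogue of 29 (ring D replaced by a 3-oxocyclobutane spiro-fused at C13) | C[C@@H]1C[C@@H](O)[C@H]2[C@@](C)(CO)CCC[C@]2(C)[C@@]12CC(=O)C1(CC(=O)C1)O2
A7 | alternative 3 | (8βH)-6β,19-dihydroxy-12-oxo-9α,13-epoxylabdan-15,16-olide (C13 as in 29) | C[C@@H]1C[C@@H](O)[C@H]2[C@@](C)(CO)CCC[C@]2(C)[C@@]12CC(=O)[C@]1(CC(=O)OC1)O2
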